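| flask | electrophile | nucleophile | protic impurity | remark | time |
|---|---|---|---|---|---|
| autumn | 0.050 M | 0.069 M | 1 mM | run made earlier |  |
| dawn | 0.050 M | 0.11 M | 1 mM | run made earlier |  |
| ash | 0.050 M | 0.0520 M | 1.00 mM |  | 3.0 h |
| birch | 0.050 M | 0.0680 M | 1.00 mM |  | 3.0 h |
| larch | 0.050 M | 0.0890 M | 1.00 mM |  | 3.0 h |

| run | time / min | electrophile / % | target / % |
|---|---|---|---|
| autumn | 20.0 | 66 | 28 |
| autumn | 40.0 | 49 | 34 |
| autumn | 50.0 | 44 | 31 |
| autumn | 80.0 | 31 | 32 |
| autumn | 90.0 | 33 | 30 |
| autumn | 120 | 24 | 32 |
| dawn | 6.00 | 78 | 20 |
| dawn | 20.0 | 47 | 38 |
| dawn | 40.0 | 30 | 40 |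
| dawn | 50.0 | 26 | 39 |
| dawn | 80.0 | 16 | 38 |
| dawn | 90.0 | 15 | 35 |
| dawn | 120 | 9 | 34 |

(scatter of a reading: 1.5 percentage points)

- in percentages every species weighs as the electrophile in it: one side product counts as two
- candidate steps: nucleophile + target -> over-reaction product; nucleophile + acid set free <-> protonated nucleophile; electrophile + target -> side product; electrophile + nucleophile -> acid set free + target; nucleophile + protic impurity -> quenched reagent

1. part of the electrophile that has reacted at the end, ash
2. part of the electrophile that has reacted at the end, birch
3. part of the electrophile that has reacted at the end, larch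
4. what raising the concentration of nucleophile from its lowest to its highest value here does to the part of the electrophile that has reacted (changes below 5 percentage points count as none) (it falls / it rises / no change)

- I read ash, birch and larch at 3.0 h, later than the last reading of either earlier run, so I want a quantity that carries across both nucleophile charge and time. I try the reach: the natural logarithm of charged electrophile over electrophile left, divided by the nucleophile charged.
- At 120 min the reach is 20.7 M⁻¹ in autumn and 21.9 M⁻¹ in dawn, close for two different nucleophile charges at 0.050 M of electrophile. At 80.0 min the two runs give a mean of 16.8 M⁻¹.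
- The protic impurity comes first on my ladder, whatever its speed: its charge is 1.92% of ash's nucleophile, so I drop it from my reckoning.
- Next comes the start. Dawn's first reading, treated as pseudo-first-order, gives ash a half-life of electrophile of 35.4 min.
- Then comes the late decay. With a mean reach of 21.3 M⁻¹ at 120 min, the gain since 80.0 min gives ash a half-life of 119 min, longer than at the start and longer than the 60.0 min still to run. So I expect ash still to hold electrophile when I read it.
- From 120 min to 3.0 h time grows by the same factor as from 80.0 min to 120 min; I assume that equal factors of time bring equal gains, and so I add the same gain. That gives 25.8 M⁻¹, the reach at the time of reading.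
- My reckoning is then 73.8% reacted in ash, 82.6% in birch and 89.9% in larch, a rise of 16 percentage points.
- The forecast, holding that “More nucleophile means more conversion”, gives 76%, 84% and 92%, each above mine, and its trend is: it rises.
- The flasks give 71.1%, 80.7% and 89.0%; the trend is: it rises, by 18 points.

    nucleophile + target → over-reaction product (k = 0.230 M⁻¹ min⁻¹)
    nucleophile + acid set free ⇌ protonated nucleophile, settled at all times (K = 740 M⁻¹)
    electrophile + target → side product (k = 0.200 M⁻¹ min⁻¹)
    electrophile + nucleophile → acid set free + target (k = 0.420 M⁻¹ min⁻¹)
    nucleophile + protic impurity → quenched reagent (k = 4.20 M⁻¹ min⁻¹)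

- In larch, electrophile + nucleophile to acid set free + target has 92% of its turnover up to the reading behind it by 1.50 h, when free nucleophile stands at 15.7% of its charge. Larch's electrophile + target to side product passes the midpoint of its turnover up to the reading at 0.898 h. Read back, the reach is 23.8 M⁻¹ in ash, 24.2 M⁻¹ in birch and 24.9 M⁻¹ in larch, against my 25.8 M⁻¹. The reach belongs to one electrophile charge: a neighbour of larch with 0.085 M of electrophile, all else held, keeps 21% of its electrophile at the reading, a reach of 17.7 M⁻¹, lower than larch's.

Readings and results come from a simulation from invented constants; the scatter is artificial.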